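**Plan**
- Last cut: each 1,5-dialdehyde arm OHC–C(=CHCH3)–CH–CH2–CHO is re-joined between its two formyl carbons to a cis-cyclopentane-1,2-diol (glycol-cleavage retron, carried as its acetonide).
- Main cut: both ester C(=O)–CH2 bonds are cut at once, each together with the ring bond CH–C(=CHCH3) and the acyl C–O bond. This leaves diol 13, two CO and two molecules of dienyl triflate 21.
- Enabling feature: in the re-closed arm the ester CH2 sits outside a five-membered carbocycle, on the ring carbon next to the ethylidene-bearing carbon. This 2-(2-alkylidenecyclopentyl)acetate is exactly what 5-exo carbopalladation of a 2-triflyloxy-1,6-diene followed by CO insertion delivers.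
- Forward, core: the cyclopentane is present in 1 and is substituted by a three-component coupling. A temporary δ-lactone ring is annulated (step 3), hydrogenated to the trans fusion, used as a chair template for the side-chain centre, and opened by hydride (step 8).
- Forward, arms: the dioxolane of 21 comes from 2-deoxy-L-ribose. The two arm cyclopentanes arise in step 16 and are cleaved open in step 18.
- Stereochemistry: the C–O centre of 1 sets the ring CH3 and CH2OH (trans, trans). The free ring OH directs H2 to set the fourth ring centre. The locked lactone chair sets the side-chain CH (equatorial). The sugar diol sets each arm CH (convex face). The Z-enol triflate sets each E-ethylidene.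

Key step: step 16

Assumption: the target is drawn and handled as the open tetra-aldehyde diol, although its free hydroxyls may equilibrate with cyclic hemiacetals in solution.

**Part A: diol 13 (steps 1–10)**

Step 1
Reactants: 1 (R)-4-(tert-butyldimethylsilyloxy)cyclopent-2-en-1-one
Product: 3 (2S,3R,4R)-4-(tert-butyldimethylsilyloxy)-2-(hydroxymethyl)-3-methylcyclopentan-1-one, via lithium enolate 2 (not isolated)
Conditions: MeLi, CuI, Et2O, 0 °C; 1, −78 °C; monomeric CH2O in THF, −78 °C; aq NH4Cl
Reagents that add atoms: methyllithium (used as Me2CuLi) [Li]C; formaldehyde C=O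
Why: Tandem conjugate addition–aldol (three-component coupling on a 4-oxycyclopentenone), in which the cuprate should deliver methyl anti to the silyloxy group and enolate 2 should take up formaldehyde anti to the new methyl group, giving the trans,trans array.

Step 2
Reactants: 3 (2S,3R,4R)-4-(tert-butyldimethylsilyloxy)-2-(hydroxymethyl)-3-methylcyclopentan-1-one
Product: 4 [(1S,2R,3R)-3-(tert-butyldimethylsilyloxy)-2-methyl-5-oxocyclopentyl]methyl 2-(diethoxyphosphoryl)acetate
Conditions: (EtO)2P(O)CH2CO2H, DCC, DMAP (cat.), CH2Cl2, 0 °C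
Reagents that add atoms: diethylphosphonoacetic acid CCOP(=O)(CC(=O)O)OCC
Why: Steglich esterification of the primary alcohol under nearly neutral conditions that spare the β-oxygenated ketone and touch no stereocentre.

Step 3
Reactants: 4 [(1S,2R,3R)-3-(tert-butyldimethylsilyloxy)-2-methyl-5-oxocyclopentyl]methyl 2-(diethoxyphosphoryl)acetate
Product: 5 (6R,7R,7aR)-6-(tert-butyldimethylsilyloxy)-7-methyl-5,6,7,7a-tetrahydrocyclopenta[c]pyran-3(1H)-one
Conditions: LiCl, i-Pr2NEt, MeCN, rt
Reagents that add atoms: none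
Why: Intramolecular Horner–Wadsworth–Emmons olefination under Masamune–Roush conditions, where the acidic phosphonate is deprotonated in preference to the ketone and the six-ring closure should be faster than β-elimination of the acyloxy or silyloxy group.

Step 4
Reactants: 5 (6R,7R,7aR)-6-(tert-butyldimethylsilyloxy)-7-methyl-5,6,7,7a-tetrahydrocyclopenta[c]pyran-3(1H)-one
Product: 6 (6R,7R,7aR)-6-hydroxy-7-methyl-5,6,7,7a-tetrahydrocyclopenta[c]pyran-3(1H)-one
Conditions: aq HF (48%), MeCN, 0 °C to rt
Reagents that add atoms: none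
Why: Acidic fluoride desilylation frees the homoallylic hydroxyl needed as a directing group without base-induced isomerisation of the unsaturated lactone.

Step 5
Reactants: 6 (6R,7R,7aR)-6-hydroxy-7-methyl-5,6,7,7a-tetrahydrocyclopenta[c]pyran-3(1H)-one
Product: 7 (4aS,6R,7R,7aS)-6-hydroxy-7-methylhexahydrocyclopenta[c]pyran-3(1H)-one (trans-fused)
Conditions: [Ir(cod)(PCy3)(py)]PF6 (cat.), H2 (1 atm), CH2Cl2, 0 °C to rt
Reagents that add atoms: none
Why: Hydroxyl-directed homogeneous hydrogenation with Crabtree's catalyst, in which iridium binds the C-6 hydroxyl and should deliver hydrogen to the ring-fusion carbon C-4a from the same face, overriding the steric bias and giving the trans ring fusion.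

Step 6
Reactants: 7 (4aS,6R,7R,7aS)-6-hydroxy-7-methylhexahydrocyclopenta[c]pyran-3(1H)-one
Product: 9 (4S,4aR,6R,7R,7aS)-4-(benzyloxymethyl)-6-hydroxy-7-methylhexahydrocyclopenta[c]pyran-3(1H)-one (axial epimer), via dilithium enolate 8 (not isolated)
Conditions: LDA (2.2 equiv), THF, −78 °C; BnOCH2Cl (1.1 equiv), −78 to −40 °C; AcOH
Reagents that add atoms: benzyl chloromethyl ether ClCOCc1ccccc1
Why: Lactone enolate alkylation through the alkoxide–enolate dianion, whose carbon is the more nucleophilic site, with stereoelectronically preferred axial attack on the rigid trans-fused half-chair expected to place the new group axial.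

Step 7
Reactants: 9 (4S,4aR,6R,7R,7aS)-4-(benzyloxymethyl)-6-hydroxy-7-methylhexahydrocyclopenta[c]pyran-3(1H)-one
Product: 10 (4R,4aR,6R,7R,7aS)-4-(benzyloxymethyl)-6-hydroxy-7-methylhexahydrocyclopenta[c]pyran-3(1H)-one (equatorial epimer)
Conditions: DBU (cat.), BnOH (1 equiv), CH2Cl2, rt
Reagents that add atoms: none
Why: Base-catalysed epimerisation α to the lactone carbonyl (by enolisation or by reversible E1cB/oxa-Michael addition buffered with benzyl alcohol) should move the substituent into the equatorial position of the locked chair, which is the configuration of the side-chain centre of the target.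

Step 8
Reactants: 10 (4R,4aR,6R,7R,7aS)-4-(benzyloxymethyl)-6-hydroxy-7-methylhexahydrocyclopenta[c]pyran-3(1H)-one
Product: 11 (1R,2R,3S,4R)-4-[(2S)-1-(benzyloxy)-3-hydroxypropan-2-yl]-3-(hydroxymethyl)-2-methylcyclopentan-1-ol
Conditions: LiAlH4, THF, 0 °C to rt; Fieser work-up
Reagents that add atoms: none
Why: Hydride reduction opens the lactone template to the two primary alcohols that remain free in the target while the third arm stays marked as its benzyl ether, so the side-chain centre remains defined.

Step 9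
Reactants: 11 (1R,2R,3S,4R)-4-[(2S)-1-(benzyloxy)-3-hydroxypropan-2-yl]-3-(hydroxymethyl)-2-methylcyclopentan-1-ol
Product: 12 (1R,2R,3S,4R)-4-[(2R)-1-(benzyloxy)-3-(tert-butyldimethylsilyloxy)propan-2-yl]-3-[(tert-butyldimethylsilyloxy)methyl]-2-methylcyclopentan-1-ol
Conditions: TBSCl (2.1 equiv), imidazole, CH2Cl2, −10 to 0 °C
Reagents that add atoms: tert-butyldimethylsilyl chloride CC(C)(C)[Si](C)(C)Cl
Why: Selective silyl ether formation at the two primary hydroxyls, which react much faster than the hindered secondary ring hydroxyl.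

Step 10
Reactants: 12 (1R,2R,3S,4R)-4-[(2R)-1-(benzyloxy)-3-(tert-butyldimethylsilyloxy)propan-2-yl]-3-[(tert-butyldimethylsilyloxy)methyl]-2-methylcyclopentan-1-ol
Product: 13 (1R,2R,3S,4R)-4-[(2R)-1-(tert-butyldimethylsilyloxy)-3-hydroxypropan-2-yl]-3-[(tert-butyldimethylsilyloxy)methyl]-2-methylcyclopentan-1-ol
Conditions: H2 (1 atm), Pd/C, EtOAc, rt
Reagents that add atoms: none
Why: Catalytic hydrogenolysis of the benzyl ether in a neutral solvent leaves the silyl ethers in place and frees exactly the two hydroxyls that are acylated in the target.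

**Part B: triflate 21 (steps 11–15)**

Step 11
Reactants: 14 2-deoxy-L-ribose (2-deoxy-L-erythro-pentose)
Product: 15 2-deoxy-3,4-O-isopropylidene-L-erythro-pentopyranose
Conditions: 2-methoxypropene, PPTS (cat.), EtOAc, −10 °C to rt
Reagents that add atoms: 2-methoxypropene C=C(C)OC
Why: Kinetic acetonide formation on the cis-3,4-diol of the pyranose form, which fixes the two sugar stereocentres in a cis-dioxolane.

Step 12
Reactants: 15 2-deoxy-3,4-O-isopropylidene-L-erythro-pentopyranose
Product: 16 [(4S,5R)-5-allyl-2,2-dimethyl-1,3-dioxolan-4-yl]methanol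
Conditions: Ph3PCH3Br, KOt-Bu, THF, 0 °C to rt
Reagents that add atoms: methyltriphenylphosphonium bromide C[P+](c1ccccc1)(c1ccccc1)c1ccccc1.[Br-]
Why: Wittig methylenation of the lactol through its open hydroxy-aldehyde form installs the terminal alkene and releases the primary alcohol.

Step 13
Reactants: 16 [(4S,5R)-5-allyl-2,2-dimethyl-1,3-dioxolan-4-yl]methanol
Product: 18 1-[(4S,5R)-5-allyl-2,2-dimethyl-1,3-dioxolan-4-yl]propan-1-ol (carbinol epimers), via aldehyde 17 (not isolated)
Conditions: (COCl)2, DMSO, CH2Cl2, −78 °C; Et3N; EtMgBr (excess), −78 to 0 °C; aq NH4Cl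
Reagents that add atoms: ethylmagnesium bromide CC[Mg]Br
Why: Swern oxidation followed by Grignard addition in the same flask, so that the epimerisable cis-dioxolane aldehyde 17 is never handled, and the new carbinol centre is irrelevant because it is oxidised next.

Step 14
Reactants: 18 1-[(4S,5R)-5-allyl-2,2-dimethyl-1,3-dioxolan-4-yl]propan-1-ol
Product: 19 1-[(4R,5R)-5-allyl-2,2-dimethyl-1,3-dioxolan-4-yl]propan-1-one
Conditions: Dess–Martin periodinane, CH2Cl2, rt
Reagents that add atoms: none
Why: Dess–Martin oxidation converts both carbinol epimers into one ethyl ketone under non-basic conditions that do not epimerise the α-alkoxy centre.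

Step 15
Reactants: 19 1-[(4R,5R)-5-allyl-2,2-dimethyl-1,3-dioxolan-4-yl]propan-1-one
Product: 21 (Z)-1-[(4R,5R)-5-allyl-2,2-dimethyl-1,3-dioxolan-4-yl]prop-1-en-1-yl trifluoromethanesulfonate, via potassium Z-enolate 20 (not isolated)
Conditions: KHMDS, THF, −78 °C; Comins' reagent, −78 °C
Reagents that add atoms: N-(5-chloropyridin-2-yl)bis(trifluoromethanesulfonimide) O=S(=O)(N(c1ccc(Cl)cn1)S(=O)(=O)C(F)(F)F)C(F)(F)F
Why: Kinetic enolisation at the less hindered ethyl CH2 followed by O-sulfonylation (enol triflate synthesis), in which allylic strain between the methyl group and the branched dioxolanyl group should favour the Z(O)-enolate and thus place OTf cis to CH3.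

**Part C: union and endgame (steps 16–18)**

Step 16
Reactants: 13 (1R,2R,3S,4R)-4-[(2R)-1-(tert-butyldimethylsilyloxy)-3-hydroxypropan-2-yl]-3-[(tert-butyldimethylsilyloxy)methyl]-2-methylcyclopentan-1-ol; 21 (Z)-1-[(4R,5R)-5-allyl-2,2-dimethyl-1,3-dioxolan-4-yl]prop-1-en-1-yl trifluoromethanesulfonate (two molecules enter)
Product: 23 bis-ester of diol 13 in which both hydroxyls carry 2-[(3aS,4E,5S,6aR)-4-ethylidene-2,2-dimethyltetrahydro-4H-cyclopenta[d][1,3]dioxol-5-yl]acetyl groups, via primary monoester 22 (not isolated)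
Conditions: 21 (3 equiv), Pd(OAc)2 (cat.), PPh3 (cat.), CO (1 atm), Et3N, DMAP, DMF, 70 °C
Reagents that add atoms: carbon monoxide [C-]#[O+]
Why: Pd(0) inserts into the C–OTf bond of 21 with retention, the cationic vinyl-Pd adds syn across the tethered terminal alkene, CO inserts into the resulting primary σ-alkyl-Pd bond (this makes the C(=O)–CH2 bond), and the acyl-Pd is passed by DMAP to a free hydroxyl of 13, first the primary one (22) and then the ring carbinol, so that five components should give 23 in one flask. The closest known reaction type is the domino Heck cyclisation–alkoxycarbonylation of 2-halo- or 2-triflyloxy-1,6-dienes to 2-(2-alkylidenecyclopentyl)acetates. Each of the two new cyclopentane rings closes in the 5-exo-trig mode. Each new CH stereocentre is controlled by the cis-fused dioxolane, because the alkene should insert with its CH2–Pd terminus on the convex face, anti to both ring oxygens, which gives the S configuration, while retention at the vinyl carbon turns the Z-triflate into the E-ethylidene group. The step needs ring closure to outrun CO capture of the vinyl-Pd and CO capture to outrun β-hydride loss from the alkyl-Pd; the cis-dioxolane holds vinyl-Pd and alkene gauche for a fast closure, vinyl-acyl-Pd formation is reversible while a bulky alcohol traps it only slowly, and the CO-saturated solution intercepts the alkyl-Pd. Site selectivity is secured because only the two hydroxyls that bear acyl groups in the target are free in 13.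

Step 17
Reactants: 23 bis-ester of diol 13 with two acetonide-protected arms
Product: 24 hexaol in which both arms are 2-[(1S,2E,3S,4R)-2-ethylidene-3,4-dihydroxycyclopentyl]acetates and both primary core hydroxyls are free
Conditions: TFA, H2O, THF, 0 °C to rt
Reagents that add atoms: none
Why: Mild aqueous acid hydrolysis removes both acetonides and both primary silyl ethers in one operation, under conditions in which the esters should survive and acyl migration is slower than under base.

Step 18
Reactants: 24 hexaol with two cis-cyclopentane-1,2-diol arms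
Product: 25 target CNP0192766.1
Conditions: NaIO4, THF, pH 7 buffer, 0 °C
Reagents that add atoms: none
Why: Malaprade glycol cleavage opens both cis-1,2-diols to the enal and acetaldehyde termini, does not touch the non-vicinal primary alcohols, leaves the S arm centres and E alkenes unchanged, and removes the four helper stereocentres.

**Compound list**
1 | (R)-4-(tert-butyldimethylsilyloxy)cyclopent-2-en-1-one | O=C1C[C@@H](O[Si](C)(C)C(C)(C)C)C=C1 | starting material
2 | lithium (3R,4R)-4-(tert-butyldimethylsilyloxy)-3-methylcyclopent-1-en-1-olate | [Li]OC1=C[C@@H](C)[C@H](O[Si](C)(C)C(C)(C)C)C1 | intermediate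
3 | (2S,3R,4R)-4-(tert-butyldimethylsilyloxy)-2-(hydroxymethyl)-3-methylcyclopentan-1-one | O=C1C[C@@H](O[Si](C)(C)C(C)(C)C)[C@H](C)[C@H]1CO | intermediate
4 | [(1S,2R,3R)-3-(tert-butyldimethylsilyloxy)-2-methyl-5-oxocyclopentyl]methyl 2-(diethoxyphosphoryl)acetate | O=C1C[C@@H](O[Si](C)(C)C(C)(C)C)[C@H](C)[C@H]1COC(=O)CP(=O)(OCC)OCC | intermediate
5 | (6R,7R,7aR)-6-(tert-butyldimethylsilyloxy)-7-methyl-5,6,7,7a-tetrahydrocyclopenta[c]pyran-3(1H)-one | O=C1C=C2C[C@@H](O[Si](C)(C)C(C)(C)C)[C@H](C)[C@H]2CO1 | intermediate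
6 | (6R,7R,7aR)-6-hydroxy-7-methyl-5,6,7,7a-tetrahydrocyclopenta[c]pyran-3(1H)-one | O=C1C=C2C[C@@H](O)[C@H](C)[C@H]2CO1 | intermediate
7 | (4aS,6R,7R,7aS)-6-hydroxy-7-methylhexahydrocyclopenta[c]pyran-3(1H)-one, trans-fused | O=C1C[C@@H]2C[C@@H](O)[C@H](C)[C@H]2CO1 | intermediate
8 | dilithium alkoxide–enolate of 7 | [Li]OC1=C[C@@H]2C[C@@H](O[Li])[C@H](C)[C@H]2CO1 | intermediate
9 | (4S,4aR,6R,7R,7aS)-4-(benzyloxymethyl)-6-hydroxy-7-methylhexahydrocyclopenta[c]pyran-3(1H)-one, axial epimer | O=C1[C@H](COCc3ccccc3)[C@@H]2C[C@@H](O)[C@H](C)[C@H]2CO1 | intermediate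
10 | (4R,4aR,6R,7R,7aS)-4-(benzyloxymethyl)-6-hydroxy-7-methylhexahydrocyclopenta[c]pyran-3(1H)-one, equatorial epimer | O=C1[C@@H](COCc3ccccc3)[C@@H]2C[C@@H](O)[C@H](C)[C@H]2CO1 | intermediate
11 | (1R,2R,3S,4R)-4-[(2S)-1-(benzyloxy)-3-hydroxypropan-2-yl]-3-(hydroxymethyl)-2-methylcyclopentan-1-ol | OC[C@@H](COCc1ccccc1)[C@@H]2C[C@@H](O)[C@H](C)[C@H]2CO | intermediate
12 | (1R,2R,3S,4R)-4-[(2R)-1-(benzyloxy)-3-(tert-butyldimethylsilyloxy)propan-2-yl]-3-[(tert-butyldimethylsilyloxy)methyl]-2-methylcyclopentan-1-ol | CC(C)(C)[Si](C)(C)OC[C@@H](COCc1ccccc1)[C@@H]2C[C@@H](O)[C@H](C)[C@H]2CO[Si](C)(C)C(C)(C)C | intermediate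
13 | (1R,2R,3S,4R)-4-[(2R)-1-(tert-butyldimethylsilyloxy)-3-hydroxypropan-2-yl]-3-[(tert-butyldimethylsilyloxy)methyl]-2-methylcyclopentan-1-ol | OC[C@H](CO[Si](C)(C)C(C)(C)C)[C@@H]1C[C@@H](O)[C@H](C)[C@H]1CO[Si](C)(C)C(C)(C)C | intermediate
14 | 2-deoxy-L-ribose, (3R,4S)-3,4,5-trihydroxypentanal, sold as the pyranose | O=CC[C@@H](O)[C@@H](O)CO | starting material
15 | 2-deoxy-3,4-O-isopropylidene-L-erythro-pentopyranose | OC1C[C@H]2OC(C)(C)O[C@H]2CO1 | intermediate
16 | [(4S,5R)-5-allyl-2,2-dimethyl-1,3-dioxolan-4-yl]methanol | C=CC[C@H]1OC(C)(C)O[C@H]1CO | intermediate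
17 | (4R,5R)-5-allyl-2,2-dimethyl-1,3-dioxolane-4-carbaldehyde | C=CC[C@H]1OC(C)(C)O[C@H]1C=O | intermediate
18 | 1-[(4S,5R)-5-allyl-2,2-dimethyl-1,3-dioxolan-4-yl]propan-1-ol, carbinol epimers | C=CC[C@H]1OC(C)(C)O[C@H]1C(O)CC | intermediate
19 | 1-[(4R,5R)-5-allyl-2,2-dimethyl-1,3-dioxolan-4-yl]propan-1-one | C=CC[C@H]1OC(C)(C)O[C@H]1C(=O)CC | intermediate
20 | potassium Z(O)-enolate of 19 | C=CC[C@H]1OC(C)(C)O[C@H]1/C(O[K])=C/C | intermediate
21 | (Z)-1-[(4R,5R)-5-allyl-2,2-dimethyl-1,3-dioxolan-4-yl]prop-1-en-1-yl trifluoromethanesulfonate | C=CC[C@H]1OC(C)(C)O[C@H]1/C(OS(=O)(=O)C(F)(F)F)=C/C | intermediate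
22 | monoester of 13, acylated at the primary hydroxyl by the 2-[(3aS,4E,5S,6aR)-4-ethylidene-2,2-dimethyltetrahydro-4H-cyclopenta[d][1,3]dioxol-5-yl]acetyl group | O=C(C[C@@H]1C[C@H]2OC(C)(C)O[C@H]2/C1=C/C)OC[C@H](CO[Si](C)(C)C(C)(C)C)[C@@H]3C[C@@H](O)[C@H](C)[C@H]3CO[Si](C)(C)C(C)(C)C | intermediate
23 | bis-ester of 13, the same acyl group on the primary and on the ring hydroxyl | O=C(C[C@@H]1C[C@H]2OC(C)(C)O[C@H]2/C1=C/C)OC[C@H](CO[Si](C)(C)C(C)(C)C)[C@@H]3C[C@@H](OC(=O)C[C@@H]4C[C@H]5OC(C)(C)O[C@H]5/C4=C/C)[C@H](C)[C@H]3CO[Si](C)(C)C(C)(C)C | intermediate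
24 | hexaol, both arms 2-[(1S,2E,3S,4R)-2-ethylidene-3,4-dihydroxycyclopentyl]acetates | O=C(C[C@@H]1C[C@@H](O)[C@@H](O)/C1=C/C)OC[C@H](CO)[C@@H]2C[C@@H](OC(=O)C[C@@H]3C[C@@H](O)[C@@H](O)/C3=C/C)[C@H](C)[C@H]2CO | intermediate
25 | CNP0192766.1, bis[(3S,4E)-4-formyl-3-(2-oxoethyl)hex-4-enoate] of the cyclopentane tetraol | C/C=C(/C=O)[C@@H](CC=O)CC(=O)OC[C@H](CO)[C@@H]1C[C@@H](OC(=O)C[C@H](CC=O)/C(C=O)=C\C)[C@H](C)[C@H]1CO | target

**Step count**
- Total step count: 18.
- Longest linear sequence: 13 steps (steps 1–10, then 16–18).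

**Steps most likely to fail**

Step 16
- What may go wrong: capture of the acyl-palladium by the hindered ring hydroxyl may be too slow. Then β-hydride loss from the alkyl-palladium, carbonylation of the vinyl-palladium before ring closure, or an incomplete second acylation could take over.
- Fallback: it separates C–C from C–O bond formation and sets out from 21.
  - The same cyclisation–carbonylation is run with methanol as co-solvent to give the methyl ester F1.
  - Saponification with LiOH gives the acid F2.
  - F2 is attached twice to diol 13 by Yamaguchi mixed-anhydride esterification, which comes back to the route at 23.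

Step 5
- What may go wrong: facial selectivity may be poor (competing delivery of hydrogen from the open face, giving the cis fusion), or the iridium catalyst may deactivate before conversion.
- Fallback: it sets the centre by substitution with inversion instead of hydrogenation and sets out from 3.
  - Silylation of the primary hydroxyl gives the bis-silyl ketone F3.
  - L-Selectride reduction from the open face gives the 1,2-cis alcohol F4.
  - Mesylation gives the mesylate F5.
  - SN2 displacement with sodium dimethyl malonate gives the malonate F6.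
  - Krapcho dealkoxycarbonylation gives the acetate ester F7.
  - Aqueous HF followed by catalytic acid removes both silyl groups and closes the lactone, which comes back to the route at 7.

Step 15
- What may go wrong: the enolate geometry may be poorly controlled, or enolisation may occur toward the dioxolane C–H, with epimerisation or opening of the acetonide.
- Fallback: it avoids enolates, builds the alkene geometry by a stereospecific trans addition to an alkyne, and sets out from 16.
  - After the Swern oxidation, aldehyde 17 is isolated and converted by Corey–Fuchs olefination into the dibromoalkene F8.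
  - n-BuLi followed by MeI gives the methyl alkyne F9.
  - O-directed radical hydrostannation with Ph3SnH and Et3B gives the vinylstannane F10.
  - Tin–iodine exchange with retention gives the Z-vinyl iodide F11.
  - F11 replaces 21 under the conditions of step 16 and so comes back to the route at 23.

Further compounds
F1 | step 16 | methyl 2-[(3aS,4E,5S,6aR)-4-ethylidene-2,2-dimethyltetrahydro-4H-cyclopenta[d][1,3]dioxol-5-yl]acetate | COC(=O)C[C@@H]1C[C@H]2OC(C)(C)O[C@H]2/C1=C/C
F2 | step 16 | 2-[(3aS,4E,5S,6aR)-4-ethylidene-2,2-dimethyltetrahydro-4H-cyclopenta[d][1,3]dioxol-5-yl]acetic acid | OC(=O)C[C@@H]1C[C@H]2OC(C)(C)O[C@H]2/C1=C/C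
F3 | step 5 | (2S,3R,4R)-4-(tert-butyldimethylsilyloxy)-2-[(tert-butyldimethylsilyloxy)methyl]-3-methylcyclopentan-1-one | O=C1C[C@@H](O[Si](C)(C)C(C)(C)C)[C@H](C)[C@H]1CO[Si](C)(C)C(C)(C)C
F4 | step 5 | (1S,2S,3R,4R)-4-(tert-butyldimethylsilyloxy)-2-[(tert-butyldimethylsilyloxy)methyl]-3-methylcyclopentan-1-ol | O[C@H]1C[C@@H](O[Si](C)(C)C(C)(C)C)[C@H](C)[C@H]1CO[Si](C)(C)C(C)(C)C
F5 | step 5 | (1S,2S,3R,4R)-4-(tert-butyldimethylsilyloxy)-2-[(tert-butyldimethylsilyloxy)methyl]-3-methylcyclopentyl methanesulfonate | CS(=O)(=O)O[C@H]1C[C@@H](O[Si](C)(C)C(C)(C)C)[C@H](C)[C@H]1CO[Si](C)(C)C(C)(C)C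
F6 | step 5 | dimethyl 2-[(1R,2S,3R,4R)-4-(tert-butyldimethylsilyloxy)-2-[(tert-butyldimethylsilyloxy)methyl]-3-methylcyclopentyl]malonate | COC(=O)C(C(=O)OC)[C@@H]1C[C@@H](O[Si](C)(C)C(C)(C)C)[C@H](C)[C@H]1CO[Si](C)(C)C(C)(C)C
F7 | step 5 | methyl 2-[(1S,2S,3R,4R)-4-(tert-butyldimethylsilyloxy)-2-[(tert-butyldimethylsilyloxy)methyl]-3-methylcyclopentyl]acetate | COC(=O)C[C@@H]1C[C@@H](O[Si](C)(C)C(C)(C)C)[C@H](C)[C@H]1CO[Si](C)(C)C(C)(C)C
F8 | step 15 | (4S,5R)-5-allyl-4-(2,2-dibromovinyl)-2,2-dimethyl-1,3-dioxolane | C=CC[C@H]1OC(C)(C)O[C@H]1C=C(Br)Br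
F9 | step 15 | (4S,5R)-5-allyl-2,2-dimethyl-4-(prop-1-yn-1-yl)-1,3-dioxolane | C=CC[C@H]1OC(C)(C)O[C@H]1C#CC
F10 | step 15 | [(Z)-1-[(4R,5R)-5-allyl-2,2-dimethyl-1,3-dioxolan-4-yl]prop-1-en-1-yl]triphenylstannane | C=CC[C@H]1OC(C)(C)O[C@H]1/C([Sn](c2ccccc2)(c2ccccc2)c2ccccc2)=C/C
F11 | step 15 | (4R,5R)-5-allyl-4-[(Z)-1-iodoprop-1-en-1-yl]-2,2-dimethyl-1,3-dioxolane | C=CC[C@H]1OC(C)(C)O[C@H]1/C(I)=C/C
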